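**Assumption (one line):** positions use the geranylgeranyl numbering of the natural product (C1′ = benzylic CH2 … C15′ = CMe2–O); the chiral catalysts/ligands (ent‑Shi ketone, D‑(–)‑DET) and Li2NiBr4 (from LiBr/NiBr2) are treated as purchasable reagents. The route is a paper design and has not been run; stereodescriptors and SMILES were checked by hand only.

## Retrosynthetic overview

1. The C10′/C11′ bromohydrin is installed last: reagent‑controlled epoxidation of the only remaining trisubstituted alkene, then SN2 bromide opening; then phenol deprotection.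
2. The bromocyclohexane comes from an enantiospecific bromonium/cation–olefin cyclization (C7′→C2′) of a Sharpless‑derived (6′S)-bromo-(7′R)-tertiary alcohol inside a 20‑membered macrolactone.
3. The 20‑membered ring is closed by a B‑alkyl Suzuki macrocyclization (C9′–C10′); the hindered tertiary ester is made intermolecularly beforehand, so no tertiary macrolactonization is needed.
4. Fragments: A (C10′–C15′ iodoalkenyl bromohydrin), B (C1′–C9′ from geranyl acetate), C (arene boronate), with B and C joined by allyl–aryl Suzuki coupling.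
5. Ring order: 20‑membered macrocycle first, then the cyclohexane (which leaves the 16‑membered macrolide).

## Forward route

### Fragment A (C10′–C15′)

**Step 1**
Reactants: 1, 6‑methylhept‑5‑en‑2‑one
Product: 2, 6‑methylhept‑5‑en‑1‑yne
Conditions: LDA, THF, –78 °C; ClP(O)(OEt)2; then LDA (2.3 equiv), –78 °C → rt
Reagents that add atoms: none
Why: Negishi methyl ketone → terminal alkyne conversion (kinetic enol phosphate, then elimination); no stereocentre.

**Step 2**
Reactants: 2, 6‑methylhept‑5‑en‑1‑yne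
Product: 3, (E)‑1‑iodo‑2,6‑dimethylhepta‑1,5‑diene
Conditions: Me3Al, Cp2ZrCl2 (cat.), CH2Cl2, rt; then I2, THF, 0 °C
Reagents that add atoms: trimethylaluminium C[Al](C)C; iodine II
Why: Zr‑catalysed carboalumination (Negishi) adds Me/Al syn, and iodinolysis with retention gives the (E)‑iodide that fixes the C10′=C11′ geometry.

**Step 3**
Reactants: 3, (E)‑1‑iodo‑2,6‑dimethylhepta‑1,5‑diene
Product: 4, (S)‑3‑[(E)‑4‑iodo‑3‑methylbut‑3‑en‑1‑yl]‑2,2‑dimethyloxirane
Conditions: ent‑Shi ketone (30 mol %), Oxone, K2CO3, Bu4NHSO4, MeCN/DMM–buffer (pH 10.5), 0 °C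
Reagents that add atoms: Oxone (KHSO5) OOS(=O)(=O)[O-].[K+]
Why: Shi asymmetric epoxidation attacks only the electron‑rich trisubstituted alkene (the iodoalkene is deactivated), and the L‑series ketone gives the (S)‑epoxide (C14′).

**Step 4**
Reactants: 4, the (S)‑epoxide
Product: 5, (3R,6E)‑3‑bromo‑7‑iodo‑2,6‑dimethylhept‑6‑en‑2‑ol
Conditions: Li2NiBr4, THF, 0 °C → rt
Reagents that add atoms: dilithium tetrabromonickelate [Li+].[Li+].Br[Ni-2](Br)(Br)Br
Why: SN2 opening by soft bromide at the less substituted epoxide carbon inverts C14′ to (R)‑Br and leaves the tertiary OH.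

### Fragment B (C1′–C9′)

**Step 5**
Reactants: 6, geranyl acetate
Product: 7, (2E,6E)‑8‑hydroxy‑3,7‑dimethylocta‑2,6‑dien‑1‑yl acetate
Conditions: SeO2 (cat.), t‑BuOOH, CH2Cl2, rt; then NaBH4, 0 °C (returns over‑oxidized enal)
Reagents that add atoms: selenium dioxide O=[Se]=O; tert‑butyl hydroperoxide CC(C)(C)OO (source of the new O)
Why: Sharpless–Umbreit allylic oxidation (ene/[2,3]) is (E)‑selective at the terminal methyl of the alkene not deactivated by the allylic acetate.

**Step 6**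
Reactants: 7, the 8‑hydroxy acetate
Product: 8, (2E)‑5‑[(2R,3R)‑3‑(hydroxymethyl)‑3‑methyloxiran‑2‑yl]‑3‑methylpent‑2‑en‑1‑yl acetate
Conditions: Ti(OiPr)4, D‑(–)‑DET, t‑BuOOH, 4 Å MS, CH2Cl2, –20 °C
Reagents that add atoms: tert‑butyl hydroperoxide CC(C)(C)OO
Why: Sharpless asymmetric epoxidation of the allylic alcohol only; D‑(–)‑tartrate gives the (6′R,7′R) epoxide.

**Step 7**
Reactants: 8, the epoxy alcohol
Product: 9, (2E,6S,7R)‑6‑bromo‑7,8‑dihydroxy‑3,7‑dimethyloct‑2‑en‑1‑yl acetate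
Conditions: Ti(OiPr)4 (1.5 equiv), NH4Br, THF/DMSO, rt
Reagents that add atoms: ammonium bromide [NH4+].[Br-]
Why: Ti‑chelate‑directed C3‑selective opening of the 2,3‑epoxy alcohol; bromide inverts C6′ to (S) and the tertiary C7′–OH (R) is retained.

**Step 8**
Reactants: 9, the bromo diol
Product: 10, (2E,6S,7R)‑6‑bromo‑7‑hydroxy‑3,7‑dimethyl‑8‑oxooct‑2‑en‑1‑yl acetate
Conditions: SO3·pyridine, DMSO, iPr2NEt, CH2Cl2, 0 °C
Reagents that add atoms: none
Why: Parikh–Doering oxidation touches only the primary alcohol and avoids glycol cleavage; the α‑carbon is quaternary, so it cannot epimerize.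

**Step 9**
Reactants: 10, the hydroxy aldehyde
Product: 11, (2E,6S,7R)‑6‑bromo‑3,7‑dimethyl‑8‑oxo‑7‑(triethylsilyloxy)oct‑2‑en‑1‑yl acetate
Conditions: TESOTf, 2,6‑lutidine, CH2Cl2, –78 °C
Reagents that add atoms: triethylsilyl triflate CC[Si](CC)(CC)OS(=O)(=O)C(F)(F)F
Why: Silylation masks the bromohydrin so later basic steps cannot close it to the epoxide.

**Step 10**
Reactants: 11, the silyloxy aldehyde
Product: 12, (2E,6S,7R)‑6‑bromo‑3,7‑dimethyl‑7‑(triethylsilyloxy)nona‑2,8‑dien‑1‑yl acetate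
Conditions: Ph3PCH3Br, KHMDS, THF, –78 → 0 °C
Reagents that add atoms: methyltriphenylphosphonium bromide C[P+](c1ccccc1)(c1ccccc1)c1ccccc1.[Br-]
Why: Wittig methylenation of a non‑enolizable aldehyde adds C9′.

### Fragment C (arene)

**Step 11**
Reactants: 13, 3‑bromo‑4‑hydroxybenzaldehyde
Product: 14, 2‑bromo‑4‑formylphenyl pivalate
Conditions: PivCl, Et3N, DMAP (cat.), CH2Cl2, 0 °C
Reagents that add atoms: pivaloyl chloride CC(C)(C)C(=O)Cl
Why: O‑acylation; the pivalate survives the Pd/base steps and later prevents phenol O‑capture of the C3′ cation.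

**Step 12**
Reactants: 14, the aryl bromide
Product: 15, 4‑formyl‑2‑(4,4,5,5‑tetramethyl‑1,3,2‑dioxaborolan‑2‑yl)phenyl pivalate
Conditions: B2pin2, Pd(dppf)Cl2, KOAc, dioxane, 85 °C
Reagents that add atoms: bis(pinacolato)diboron CC1(C)OB(OC1(C)C)B1OC(C)(C)C(C)(C)O1
Why: Miyaura borylation.

### Assembly and endgame

**Step 13**
Reactants: 12, the allylic acetate; 15, the aryl boronate
Product: 16, 2‑[(2E,6S,7R)‑6‑bromo‑3,7‑dimethyl‑7‑(triethylsilyloxy)nona‑2,8‑dien‑1‑yl]‑4‑formylphenyl pivalate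
Conditions: Pd(PPh3)4 (5 mol %), K3PO4, THF/H2O, 50 °C
Reagents that add atoms: none
Why: Suzuki–Miyaura allyl–aryl coupling through a π‑allyl‑Pd intermediate; the aryl adds to the unhindered C1′ terminus with the (E)‑alkene retained, and the unactivated secondary bromide is inert.

**Step 14**
Reactants: 16, the aldehyde
Product: 17, 3‑[(2E,6S,7R)‑6‑bromo‑3,7‑dimethyl‑7‑(triethylsilyloxy)nona‑2,8‑dien‑1‑yl]‑4‑(pivaloyloxy)benzoic acid
Conditions: NaClO2, NaH2PO4, 2‑methyl‑2‑butene, t‑BuOH/H2O, 0 °C → rt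
Reagents that add atoms: sodium chlorite [Na+].[O-]Cl=O
Why: Pinnick oxidation; the scavenger protects the alkenes.

**Step 15**
Reactants: 17, the acid; 5, the tertiary bromohydrin
Product: 18, (3R,6E)‑3‑bromo‑7‑iodo‑2,6‑dimethylhept‑6‑en‑2‑yl ester of 17
Conditions: DIC, DMAP (3 equiv), Sc(OTf)3 (0.6 equiv), CH2Cl2, –8 °C → rt
Reagents that add atoms: none
Why: Sc(OTf)3/DMAP‑promoted carbodiimide esterification is a method designed for tertiary alcohols; no free alkoxide forms, so the bromohydrin does not close and C14′ is untouched.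

**Step 16**
Reactants: 18, the seco ester
Product: 19, 20‑membered macrolactone (2′E,10′E,6′S,7′R,14′R) with 7′‑OTES
Conditions: 9‑BBN, THF, 0 °C → rt; then Pd(dppf)Cl2, AsPh3, aq K3PO4, DMF/THF, rt, slow addition (~1 mM)
Reagents that add atoms: none (9‑BBN delivers H only)
Why: 9‑BBN hydroborates only the monosubstituted vinyl group, and the intramolecular B‑alkyl Suzuki–Miyaura coupling forms C9′–C10′ with the (E)‑alkenyl geometry retained.

**Step 17**
Reactants: 19, the silyl ether macrocycle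
Product: 20, the 7′‑hydroxy macrocycle
Conditions: HF·pyridine, pyridine/THF, 0 °C → rt
Reagents that add atoms: none
Why: Selective Si–O cleavage; the aryl pivalate and bromides are stable.

**Step 18**
Reactants: 20, the tertiary bromohydrin macrocycle
Product: 21, bromocyclohexane‑fused 16‑membered macrolide (2′R,6′S,7′S,14′R; 10′E alkene; exocyclic C3′=CH2; phenol pivalate)
Conditions: Tf2O, 2,6‑di‑tert‑butyl‑4‑methylpyridine, CH2Cl2, –78 → –40 °C, high dilution
Reagents that add atoms: none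
Why: Bromonium‑initiated cation–olefin cyclization: the tertiary triflate ionizes with anti C6′–Br participation, C2′=C3′ attacks C7′ anti to Br through a chair (net retention at C7′ → S; C1′ equatorial → 2′R), and the hindered base removes the least hindered methyl proton to give the exocyclic alkene.

**Step 19**
Reactants: 21, the cyclized alkene
Product: 22, the (10′S,11′S)‑epoxide of 21
Conditions: ent‑Shi ketone, Oxone, K2CO3, Bu4NHSO4, MeCN/DMM–buffer (pH 10.5), 0 °C
Reagents that add atoms: Oxone OOS(=O)(=O)[O-].[K+]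
Why: Shi epoxidation under reagent control (same facial sense as Step 3) of the only trisubstituted alkene; the hindered 1,1‑disubstituted exocyclic alkene is a poor substrate.

**Step 20**
Reactants: 22, the epoxide
Product: 23, bromophycolide H O‑pivalate
Conditions: Li2NiBr4, THF, 0 °C → rt
Reagents that add atoms: dilithium tetrabromonickelate [Li+].[Li+].Br[Ni-2](Br)(Br)Br
Why: SN2 bromide opening at the secondary C10′ (inversion → R) leaves the tertiary C11′–OH (S).

**Step 21**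
Reactants: 23, the pivalate
Product: 24, bromophycolide H
Conditions: N2H4·H2O, THF/MeOH, 0 °C → rt
Reagents that add atoms: none
Why: Hydrazinolysis of the activated aryl pivalate; the hindered tertiary benzoate lactone, the bromides and the bromohydrin survive these non‑alkoxide conditions.

## Compound list

1 | 6‑methylhept‑5‑en‑2‑one | CC(=O)CCC=C(C)C | starting material
2 | 6‑methylhept‑5‑en‑1‑yne | C#CCCC=C(C)C | intermediate
3 | (E)‑1‑iodo‑2,6‑dimethylhepta‑1,5‑diene | I/C=C(\C)CCC=C(C)C | intermediate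
4 | (S)‑3‑[(E)‑4‑iodo‑3‑methylbut‑3‑en‑1‑yl]‑2,2‑dimethyloxirane | I/C=C(\C)CC[C@@H]1OC1(C)C | intermediate
5 | (3R,6E)‑3‑bromo‑7‑iodo‑2,6‑dimethylhept‑6‑en‑2‑ol | I/C=C(\C)CC[C@@H](Br)C(C)(C)O | intermediate
6 | geranyl acetate | CC(=O)OC/C=C(\C)CCC=C(C)C | starting material
7 | (2E,6E)‑8‑hydroxy‑3,7‑dimethylocta‑2,6‑dien‑1‑yl acetate | CC(=O)OC/C=C(\C)CC/C=C(\C)CO | intermediate
8 | (2E)‑5‑[(2R,3R)‑3‑(hydroxymethyl)‑3‑methyloxiran‑2‑yl]‑3‑methylpent‑2‑en‑1‑yl acetate | CC(=O)OC/C=C(\C)CC[C@H]1O[C@]1(C)CO | intermediate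
9 | (2E,6S,7R)‑6‑bromo‑7,8‑dihydroxy‑3,7‑dimethyloct‑2‑en‑1‑yl acetate | CC(=O)OC/C=C(\C)CC[C@H](Br)[C@](C)(O)CO | intermediate
10 | (2E,6S,7R)‑6‑bromo‑7‑hydroxy‑3,7‑dimethyl‑8‑oxooct‑2‑en‑1‑yl acetate | CC(=O)OC/C=C(\C)CC[C@H](Br)[C@](C)(O)C=O | intermediate
11 | (2E,6S,7R)‑6‑bromo‑3,7‑dimethyl‑8‑oxo‑7‑(triethylsilyloxy)oct‑2‑en‑1‑yl acetate | CC(=O)OC/C=C(\C)CC[C@H](Br)[C@](C)(O[Si](CC)(CC)CC)C=O | intermediate
12 | (2E,6S,7R)‑6‑bromo‑3,7‑dimethyl‑7‑(triethylsilyloxy)nona‑2,8‑dien‑1‑yl acetate | CC(=O)OC/C=C(\C)CC[C@H](Br)[C@](C)(O[Si](CC)(CC)CC)C=C | intermediate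
13 | 3‑bromo‑4‑hydroxybenzaldehyde | O=Cc1ccc(O)c(Br)c1 | starting material
14 | 2‑bromo‑4‑formylphenyl pivalate | O=Cc1ccc(OC(=O)C(C)(C)C)c(Br)c1 | intermediate
15 | 4‑formyl‑2‑(pinacolatoboryl)phenyl pivalate | O=Cc1ccc(OC(=O)C(C)(C)C)c(B2OC(C)(C)C(C)(C)O2)c1 | intermediate
16 | 2‑[(2E,6S,7R)‑6‑bromo‑3,7‑dimethyl‑7‑(triethylsilyloxy)nona‑2,8‑dien‑1‑yl]‑4‑formylphenyl pivalate | O=Cc1ccc(OC(=O)C(C)(C)C)c(C/C=C(\C)CC[C@H](Br)[C@](C)(O[Si](CC)(CC)CC)C=C)c1 | intermediate
17 | 3‑[(2E,6S,7R)‑6‑bromo‑3,7‑dimethyl‑7‑(triethylsilyloxy)nona‑2,8‑dien‑1‑yl]‑4‑(pivaloyloxy)benzoic acid | OC(=O)c1ccc(OC(=O)C(C)(C)C)c(C/C=C(\C)CC[C@H](Br)[C@](C)(O[Si](CC)(CC)CC)C=C)c1 | intermediate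
18 | (3R,6E)‑3‑bromo‑7‑iodo‑2,6‑dimethylhept‑6‑en‑2‑yl ester of 17 | I/C=C(\C)CC[C@@H](Br)C(C)(C)OC(=O)c1ccc(OC(=O)C(C)(C)C)c(C/C=C(\C)CC[C@H](Br)[C@](C)(O[Si](CC)(CC)CC)C=C)c1 | intermediate
19 | 20‑membered macrolactone: 15′‑lactone of 3‑[(2E,6S,7R,10E,14R)‑6,14‑dibromo‑15‑hydroxy‑3,7,11,15‑tetramethyl‑7‑(triethylsilyloxy)hexadeca‑2,10‑dien‑1‑yl]‑4‑(pivaloyloxy)benzoic acid | C1/C=C(\C)CC[C@@H](Br)C(C)(C)OC(=O)c2ccc(OC(=O)C(C)(C)C)c(c2)C/C=C(\C)CC[C@H](Br)[C@](C)(O[Si](CC)(CC)CC)C1 | intermediate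
20 | 7′‑hydroxy analogue of 19 (6′S,7′R bromohydrin) | C1/C=C(\C)CC[C@@H](Br)C(C)(C)OC(=O)c2ccc(OC(=O)C(C)(C)C)c(c2)C/C=C(\C)CC[C@H](Br)[C@](C)(O)C1 | intermediate
21 | O‑pivaloyl 10′,11′‑alkene precursor (2′R,6′S,7′S,14′R,10′E; exocyclic C3′ methylene) | C=C1CC[C@H](Br)[C@@]2(C)CC/C=C(\C)CC[C@@H](Br)C(C)(C)OC(=O)c3ccc(OC(=O)C(C)(C)C)c(c3)C[C@H]12 | intermediate
22 | (10′S,11′S)‑epoxide of 21 | C=C1CC[C@H](Br)[C@@]2(C)CC[C@@H]3O[C@@]3(C)CC[C@@H](Br)C(C)(C)OC(=O)c4ccc(OC(=O)C(C)(C)C)c(c4)C[C@H]12 | intermediate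
23 | bromophycolide H O‑pivalate | C=C1CC[C@H](Br)[C@@]2(C)CC[C@@H](Br)[C@@](C)(O)CC[C@@H](Br)C(C)(C)OC(=O)c3ccc(OC(=O)C(C)(C)C)c(c3)C[C@H]12 | intermediate
24 | bromophycolide H (2′R,6′S,7′S,10′R,11′S,14′R) | C=C1CC[C@H](Br)[C@@]2(C)CC[C@@H](Br)[C@@](C)(O)CC[C@@H](Br)C(C)(C)OC(=O)c3ccc(O)c(c3)C[C@H]12 | target

## Summary

**Total steps:** 21 (fragment A: 4; fragment B: 6; fragment C: 2; assembly and endgame: 9).
**Longest linear sequence:** 15 steps (6 → 24, Steps 5–10 and 13–21).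

**Three steps most likely to fail, with fallbacks that change the approach:**

1. **Step 18 (bromonium cyclization).** The risks are endo rather than exo proton loss, simple elimination of the tertiary triflate, and Br⁺ scrambling. Fallback: replace the C3′ methyl terminator with an allylsilane (C3′–CH2SiMe3, installed on an 8‑O‑silyl geraniol by alkoxide‑directed allylic lithiation/Me3SiCl) so that desilylation gives the exocyclic alkene unambiguously. The arene would then be attached by phenoxide C‑alkylation instead of π‑allyl‑Pd chemistry, which an allylsilane would not tolerate.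

2. **Step 15 (acylation of a β‑bromo tertiary alcohol).** The risks are low conversion or DMAP‑induced epoxide closure. Fallback: form the C15′–O bond by cation capture instead of acyl transfer. Ionize 5 (for example as its tertiary trifluoroacetate in HFIP) to the configurationally defined bromonium ion and trap it with acid 17; Markovnikov opening leaves C14′ unchanged.

3. **Step 16 (20‑membered B‑alkyl Suzuki macrocyclization with a hindered borane).** Fallback: reverse the bond order. Couple 12 with epoxide 4 intermolecularly by B‑alkyl Suzuki, open the epoxide with bromide, esterify with the boronate‑bearing benzoic acid, and close the ring by an intramolecular Pd allyl–aryl Suzuki coupling at Ar–C1′.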